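**Overview**

- Retrosynthesis: the C40 chain is cut at C11'=C12' and then at C11=C12 (two Wittig reactions) into a C10 dialdehyde and two C15 phosphonium salts. Each salt is cut at C7=C8 or C7'=C8' (HWE) into a C5 phosphonate and a C10 ring aldehyde.
- Both ring aldehydes go back to one (3R,6S)-cis-enediol, and that to the 3,6-endoperoxide of safranol silyl ether, so the C3–O and C6–O bonds of both rings are cut together.
- Enabling feature: in the 3,6-epoxy ring (a 7-oxabicyclo[2.2.1]heptane) and in the 3',5',6'-triol cyclohexane ring, O3 and O6 sit cis across C3/C6 with the same absolute sense, and the rings differ only at C5. The ten carbons C1–C7 and C16–C18 of each ring are those of safranal, whose C3=C4–C5=C6 diene is locked s-cis in the ring.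
- Forward order: the 2,3-dioxabicyclo[2.2.2]octene forms first and is opened to the enediol and resolved. The epoxy branch then makes the C4–C5 epoxide and closes the O6–C3 bridge; the triol branch closes and reopens a cis-fused cyclic carbonate. The chain grows C10 → C15 twice, then C15 + C10 → C25, then C25 + C15 → C40.
- Stereochemistry: O3/O6 cis comes from the suprafacial cycloaddition and the absolute sense from lipase resolution. C5 comes from hydroxyl-directed epoxidation and hydride opening, and the bridge from double inversion at C3 (Mitsunobu, then transannular displacement). C5' comes from iodocarbonation tethered through C7', anti to O6'. The alkenes are E from HWE and from Wittig with thermal equilibration.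

Key step: step 3

Conventions: ring locants follow carotenoid numbering (C1 = CMe2, C2 = CH2, C3 = CH–O, C4, C5 = C–CH3, C6 = ring carbon bearing C7; primes for the triol ring). Compounds 4 and 5 are racemates, drawn as the enantiomer that is carried on.

Assumption: in the lipase step the (3S,6R)-antipode is taken to be the fast-acylated one (CH2–CMe2 flank as the large group of the secondary carbinol). If the enzyme preferred the other antipode, the acetate would be kept and methanolysed (K2CO3, MeOH) to the same diol 6.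

**Route**

Step 1
Reactants: 1 safranal
Product: 2 safranol
Conditions: NaBH4, CeCl3·7H2O, MeOH, 0 °C
Reagents that add atoms: none
Why: Luche 1,2-reduction delivers hydride to the formyl carbon only and leaves the conjugated cyclohexadiene untouched.

Step 2
Reactants: 2 safranol
Product: 3 safranol TBS ether
Conditions: TBSCl, imidazole, DMF, 0 °C → rt
Reagents that add atoms: tert-butyldimethylsilyl chloride, CC(C)(C)[Si](C)(C)Cl
Why: Standard silylation of the primary allylic alcohol masks O7 and leaves an electron-rich, acceptor-free diene for the cycloaddition.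

Step 3
Reactants: 3 safranol TBS ether
Product: 4 rac-3,6-endoperoxide
Conditions: O2, tetraphenylporphyrin (cat.), white LED light, CH2Cl2, −30 °C
Reagents that add atoms: dioxygen, O=O
Why: Photosensitised singlet oxygen adds as a dienophile across the termini C3 and C6 of the ring-locked s-cis diene C3=C4–C5=C6 in a concerted suprafacial [4+2] cycloaddition, the reaction type of the dye-sensitised photooxygenation of 1,3-cyclohexadienes to 2,3-dioxabicyclo[2.2.2]octenes (α-terpinene to ascaridole). The six-membered 1,2-dioxene ring (C3–O–O–C6–C5=C4) closes by cycloaddition, both C–O bonds forming in one event while the alkene shifts to C4=C5 beside the C18 methyl. The new stereocentres C3 and C6 are fixed relative to each other (O3 and O6 cis) because one O2 molecule is delivered to one face; the diene is achiral, so the adduct is racemic and the absolute sense is chosen in step 5. The step needs [4+2] over the ene mode (allylic hydrogens at C2, C7 and C18), and this is secured by the cisoid geometry enforced by the six-membered ring, by the electron-rich diene left after reduction and silylation of the formyl group, and by low temperature in an aprotic solvent.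

Step 4
Reactants: 4 rac-3,6-endoperoxide
Product: 5 rac-cis-enediol
Conditions: thiourea, MeOH, rt
Reagents that add atoms: none
Why: Thiourea reduces only the O–O bond of bicyclic endoperoxides, so both C–O bonds (and the cis relation of O3 and O6) and the C4=C5 alkene are kept.

Step 5
Reactants: 5 rac-cis-enediol
Product: 6 (3R,6S)-cis-enediol
Conditions: Burkholderia cepacia lipase (Amano PS, immobilised), vinyl acetate, tBuOMe, 30 °C, stopped just past half conversion; chromatography
Reagents that add atoms: none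
Why: Lipase-catalysed kinetic resolution by irreversible transesterification of the secondary allylic C3 carbinol (the tertiary 6-OH is inert) should acetylate the (3S,6R)-antipode and leave the (3R,6S)-diol, which fixes the absolute configuration of C3 and C6 for both end rings.

Step 6
Reactants: 6 (3R,6S)-cis-enediol
Product: 7 (3R,4R,5R,6R)-4,5-epoxy-3,6-diol
Conditions: VO(acac)2 (cat.), tBuOOH, CH2Cl2, 0 °C → rt
Reagents that add atoms: tert-butyl hydroperoxide, CC(C)(C)OO
Why: Vanadium-catalysed hydroxyl-directed epoxidation, in which both allylic hydroxyls lie on one face and deliver the peroxide oxygen to that face, sets C4 and C5 with the epoxide cis to O3 and O6.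

Step 7
Reactants: 7 (3R,4R,5R,6R)-4,5-epoxy-3,6-diol
Product: 8 (3S,4R,5R,6R)-3-O-benzoyl-4,5-epoxy-6-ol
Conditions: PhCO2H, PPh3, DIAD, THF, 0 °C → rt
Reagents that add atoms: benzoic acid, O=C(O)c1ccccc1
Why: Mitsunobu esterification inverts the secondary C3 carbinol by SN2 displacement of its oxyphosphonium ion, while the tertiary 6-OH and the epoxide do not take part.

Step 8
Reactants: 8 (3S,4R,5R,6R)-3-O-benzoyl-4,5-epoxy-6-ol
Product: 9 (3S,5R,6R)-3,5,6-triol (3-epi-triol)
Conditions: LiAlH4, THF, 0 → 40 °C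
Reagents that add atoms: none
Why: Hydride cleaves the benzoate and opens the trisubstituted epoxide at the less substituted C4 (helped by the neighbouring C3 alkoxyaluminate), so the C5–O bond and with it the C5 configuration (5-OH cis to 6-OH) is kept.

Step 9
Reactants: 9 (3S,5R,6R)-3,5,6-triol
Product: 11 (3R,5R,6R)-3,6-epoxy-5-ol 7-O-TBS ether, via 3-O-triflate 10 (not isolated)
Conditions: Tf2O (1.05 equiv), 2,6-lutidine, CH2Cl2, −78 → 0 °C
Reagents that add atoms: none
Why: Hydroxy-triflate cyclisation, in which the secondary 3-OH is sulfonylated selectively and the neutral tertiary 6-OH on the opposite face displaces it transannularly through a boat (5-exo-tet, inversion at C3), closes the 7-oxabicyclo[2.2.1]heptane, and the alkoxide-free medium avoids Grob-type fragmentation from the 1,3-related 5-hydroxyl.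

Step 10
Reactants: 11 (3R,5R,6R)-3,6-epoxy-5-ol 7-O-TBS ether
Product: 12 (3R,5R,6R)-3,6-epoxy-5,7-diol
Conditions: Bu4NF, THF, 0 °C → rt
Reagents that add atoms: none
Why: Fluoride cleaves the primary TBS ether, the only fluoride-labile group present.

Step 11
Reactants: 12 (3R,5R,6R)-3,6-epoxy-5,7-diol
Product: 13 (3R,5R,6S)-3,6-epoxy-5-hydroxy C10 aldehyde
Conditions: nPr4N[RuO4] (cat.), N-methylmorpholine N-oxide, 4 Å molecular sieves, CH2Cl2, rt
Reagents that add atoms: none
Why: Ley–Griffith oxidation converts the primary alcohol into the non-enolisable bridgehead aldehyde under neutral conditions, and the tertiary 5-OH cannot be oxidised.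

Step 12
Reactants: 13 (3R,5R,6S)-3,6-epoxy-5-hydroxy C10 aldehyde
Product: 14 5-O-TMS ether of aldehyde 13
Conditions: TMSOTf, 2,6-lutidine, CH2Cl2, −78 → 0 °C
Reagents that add atoms: trimethylsilyl trifluoromethanesulfonate, C[Si](C)(C)OS(=O)(=O)C(F)(F)F
Why: Silylation of the tertiary hydroxyl removes the β-alkoxide that could cause retro-aldol cleavage of C5–C6 under the basic olefinations that follow.

Step 13
Reactants: 14 5-O-TMS ether of aldehyde 13; 15 triethyl 3-methyl-4-phosphonocrotonate
Product: 16 left C15 dienoate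
Conditions: 15, LiN(SiMe3)2, THF, −78 °C; then 14, −78 → 0 °C
Reagents that add atoms: none
Why: Horner–Wadsworth–Emmons olefination with the stabilised C5 phosphonate anion forms C7=C8 with E geometry and brings in the 9E trisubstituted alkene, any 9Z ester being removable by chromatography.

Step 14
Reactants: 16 left C15 dienoate
Product: 17 left C15 allylic alcohol
Conditions: iBu2AlH, CH2Cl2, −78 °C; aq. KNaC4H4O6
Reagents that add atoms: none
Why: DIBAL reduces the conjugated ester to the primary allylic alcohol by 1,2-hydride delivery without touching the diene, the bridged ether or the silyl ether.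

Step 15
Reactants: 17 left C15 allylic alcohol
Product: 19 left C15 phosphonium bromide, via left C15 allylic bromide 18 (not isolated)
Conditions: CBr4, PPh3, 2,6-lutidine (cat.), CH2Cl2, −20 °C; then PPh3, EtOAc, rt
Reagents that add atoms: carbon tetrabromide, BrC(Br)(Br)Br; triphenylphosphine, c1ccc(cc1)P(c1ccccc1)c1ccccc1
Why: Appel bromination of the primary allylic alcohol under neutral conditions, then SN2 quaternisation of PPh3 at the primary carbon, gives the Wittig salt without exposing the bridged ether or the silyl ether to HBr.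

Step 16
Reactants: 19 left C15 phosphonium bromide; 20 2,7-dimethylocta-2,4,6-trienedial
Product: 22 all-E C25 apo-aldehyde, via 11Z C25 apo-aldehyde 21 (not isolated)
Conditions: NaN(SiMe3)2, THF, −78 °C; added to 20 (3 equiv), THF, −78 → 0 °C; then n-heptane, 80 °C, Ar, dark
Reagents that add atoms: none
Why: Wittig olefination of one formyl group of the symmetrical dialdehyde (in excess, to suppress double reaction) forms C11=C12 as an E/Z mixture, and the sterically hindered 11Z isomer should relax thermally to the all-E polyenal.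

Step 17
Reactants: 6 (3R,6S)-cis-enediol
Product: 23 3-O-TBDPS ether of diol 6
Conditions: TBDPSCl, imidazole, DMF, rt
Reagents that add atoms: tert-butyl(chloro)diphenylsilane, CC(C)(C)[Si](Cl)(c1ccccc1)c1ccccc1
Why: Silylation distinguishes the secondary allylic 3-OH from the hindered tertiary 6-OH and installs a group that lasts to the final step.

Step 18
Reactants: 23 3-O-TBDPS ether of diol 6
Product: 24 (3R,6S)-3-O-TBDPS-6,7-diol
Conditions: HF·pyridine, pyridine, THF, 0 °C
Reagents that add atoms: none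
Why: Buffered HF cleaves the primary TBS ether much faster than the secondary TBDPS ether and is mild enough for the tertiary allylic alcohol.

Step 19
Reactants: 24 (3R,6S)-3-O-TBDPS-6,7-diol
Product: 25 7-O-Boc carbonate
Conditions: Boc2O (1.1 equiv), DMAP (cat.), CH2Cl2, 0 °C
Reagents that add atoms: di-tert-butyl dicarbonate, CC(C)(C)OC(=O)OC(=O)OC(C)(C)C
Why: DMAP-catalysed acylation takes only the primary C7 hydroxyl, and low temperature without stronger base keeps the hindered tertiary 6-OH from closing a five-membered carbonate.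

Step 20
Reactants: 25 7-O-Boc carbonate
Product: 26 (3R,4R,5R,6R)-4-iodo 5,7-cyclic carbonate
Conditions: IBr, toluene, −85 °C; aq. Na2S2O3/NaHCO3
Reagents that add atoms: iodine monobromide, IBr
Why: Electrophilic iodocarbonation of the homoallylic tert-butyl carbonate, in which the carbonyl oxygen tethered through C7 opens the iodonium ion at the more substituted C5 (6-exo) from the C7 face with loss of the tert-butyl group, sets C5 with its oxygen trans to the 6-OH and places iodine trans at C4.

Step 21
Reactants: 26 (3R,4R,5R,6R)-4-iodo 5,7-cyclic carbonate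
Product: 27 (3R,5S,6R)-5,7-cyclic carbonate
Conditions: Bu3SnH, AIBN (cat.), toluene, 80 °C
Reagents that add atoms: none
Why: Radical chain deiodination reduces the secondary C4 radical faster than it can expel the β-carbonate or β-silyloxy group, so C4 becomes CH2 and no stereocentre is touched.

Step 22
Reactants: 27 (3R,5S,6R)-5,7-cyclic carbonate
Product: 28 (3R,5S,6R)-3-O-TBDPS-5,6,7-triol
Conditions: K2CO3, MeOH, rt
Reagents that add atoms: none
Why: Methanolysis of the cyclic carbonate frees the primary 7-OH and the tertiary 5-OH, and the TBDPS ether is stable to carbonate in methanol.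

Step 23
Reactants: 28 (3R,5S,6R)-3-O-TBDPS-5,6,7-triol
Product: 29 (3R,5S,6S)-5,6-dihydroxy C10 aldehyde
Conditions: (COCl)2, DMSO, CH2Cl2, −78 °C; Et3N, −78 → −20 °C
Reagents that add atoms: none
Why: Swern oxidation acts on the only oxidisable (primary) hydroxyl without cleaving the 6,7-glycol, and the fully substituted C6 cannot epimerise.

Step 24
Reactants: 29 (3R,5S,6S)-5,6-dihydroxy C10 aldehyde
Product: 30 5,6-bis-O-TMS ether of aldehyde 29
Conditions: TMSOTf (3 equiv), 2,6-lutidine, CH2Cl2, −78 → 0 °C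
Reagents that add atoms: trimethylsilyl trifluoromethanesulfonate, C[Si](C)(C)OS(=O)(=O)C(F)(F)F
Why: Capping both tertiary hydroxyls prevents the α-alkoxide (acyloin shift) and the β-alkoxide (retro-aldol) from forming during the olefination.

Step 25
Reactants: 30 5,6-bis-O-TMS ether of aldehyde 29; 15 triethyl 3-methyl-4-phosphonocrotonate
Product: 31 right C15 dienoate
Conditions: 15, LiN(SiMe3)2, THF, −78 °C; then 30, −78 °C → rt
Reagents that add atoms: none
Why: Horner–Wadsworth–Emmons olefination as in step 13 forms C7'=C8' with E geometry on the non-enolisable, fully protected aldehyde.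

Step 26
Reactants: 31 right C15 dienoate
Product: 32 right C15 allylic alcohol
Conditions: iBu2AlH, CH2Cl2, −78 °C; aq. KNaC4H4O6
Reagents that add atoms: none
Why: DIBAL reduces the conjugated ester to the allylic alcohol and leaves the three silyl ethers in place.

Step 27
Reactants: 32 right C15 allylic alcohol
Product: 34 right C15 phosphonium bromide, via right C15 allylic bromide 33 (not isolated)
Conditions: CBr4, PPh3, 2,6-lutidine (cat.), CH2Cl2, −20 °C; then PPh3, EtOAc, rt
Reagents that add atoms: carbon tetrabromide, BrC(Br)(Br)Br; triphenylphosphine, c1ccc(cc1)P(c1ccccc1)c1ccccc1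
Why: Neutral Appel bromination and SN2 quaternisation of PPh3 give the Wittig salt without acid, so the tertiary silyl ethers survive.

Step 28
Reactants: 34 right C15 phosphonium bromide; 22 all-E C25 apo-aldehyde
Product: 36 all-E silylated C40 carotenoid, via 11'Z isomer 35 (not isolated)
Conditions: NaN(SiMe3)2, THF, −78 °C; then 22, −78 → 0 °C; then n-heptane, 80 °C, Ar, dark
Reagents that add atoms: none
Why: Wittig olefination joins C11' to C12' as an E/Z mixture, and the hindered 11'Z isomer should equilibrate thermally to the all-E polyene.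

Step 29
Reactants: 36 all-E silylated C40 carotenoid
Product: 37 target CNP0261804.1
Conditions: Bu4NF (buffered with AcOH), THF, rt, Ar, dark; crystallisation
Reagents that add atoms: none
Why: Fluoride cleaves the TBDPS ether and the three tertiary TMS ethers without touching any stereocentre or alkene, and crystallisation in the dark should give the all-E tetrol.

**Compound list**

1 | safranal (2,6,6-trimethylcyclohexa-1,3-diene-1-carbaldehyde) | CC1=C(C=O)C(C)(C)CC=C1 | starting material
2 | safranol, (2,6,6-trimethylcyclohexa-1,3-dien-1-yl)methanol | CC1=C(CO)C(C)(C)CC=C1 | intermediate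
3 | safranol TBS ether | CC1=C(CO[Si](C)(C)C(C)(C)C)C(C)(C)CC=C1 | intermediate
4 | rac-(3R*,6S*)-3,6-endoperoxide, 1-(TBS-oxymethyl)-6,8,8-trimethyl-2,3-dioxabicyclo[2.2.2]oct-5-ene (racemate, enantiomer carried on drawn) | CC(C)(C)[Si](C)(C)OC[C@]12OO[C@H](CC1(C)C)C=C2C | intermediate
5 | rac-cis-4-(TBS-oxymethyl)-3,5,5-trimethylcyclohex-2-ene-1,4-diol (racemate, enantiomer carried on drawn) | CC(C)(C)[Si](C)(C)OC[C@]1(O)C(C)(C)C[C@@H](O)C=C1C | intermediate
6 | (3R,6S)-cis-enediol, (1R,4S)-4-(TBS-oxymethyl)-3,5,5-trimethylcyclohex-2-ene-1,4-diol | CC(C)(C)[Si](C)(C)OC[C@]1(O)C(C)(C)C[C@@H](O)C=C1C | intermediate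
7 | (3R,4R,5R,6R)-4,5-epoxy-7-(TBS-oxy) ring 3,6-diol (epoxide cis to both hydroxyls) | CC(C)(C)[Si](C)(C)OC[C@]1(O)C(C)(C)C[C@@H](O)[C@H]2O[C@@]12C | intermediate
8 | (3S,4R,5R,6R)-3-O-benzoyl-4,5-epoxy-7-(TBS-oxy) ring 6-ol (benzoate trans to epoxide and 6-OH) | CC(C)(C)[Si](C)(C)OC[C@]1(O)C(C)(C)C[C@H](OC(=O)c3ccccc3)[C@H]2O[C@@]12C | intermediate
9 | (3S,5R,6R)-7-(TBS-oxy) ring 3,5,6-triol (5-OH cis to 6-OH, 3-OH trans) | CC(C)(C)[Si](C)(C)OC[C@]1(O)C(C)(C)C[C@H](O)C[C@@]1(C)O | intermediate
10 | 3-O-triflate of triol 9 | CC(C)(C)[Si](C)(C)OC[C@]1(O)C(C)(C)C[C@H](OS(=O)(=O)C(F)(F)F)C[C@@]1(C)O | intermediate (not isolated)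
11 | (3R,5R,6R)-3,6-epoxy-5-ol 7-O-TBS ether, 1-(TBS-oxymethyl)-2,6,6-trimethyl-7-oxabicyclo[2.2.1]heptan-2-exo-ol | CC(C)(C)[Si](C)(C)OC[C@]12O[C@H](CC1(C)C)C[C@@]2(C)O | intermediate
12 | (3R,5R,6R)-1-(hydroxymethyl)-2,6,6-trimethyl-7-oxabicyclo[2.2.1]heptan-2-exo-ol | OC[C@]12O[C@H](CC1(C)C)C[C@@]2(C)O | intermediate
13 | (3R,5R,6S)-2-exo-hydroxy-2,6,6-trimethyl-7-oxabicyclo[2.2.1]heptane-1-carbaldehyde | O=C[C@]12O[C@H](CC1(C)C)C[C@@]2(C)O | intermediate
14 | 5-O-TMS ether of aldehyde 13 | O=C[C@]12O[C@H](CC1(C)C)C[C@@]2(C)O[Si](C)(C)C | intermediate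
15 | triethyl 3-methyl-4-phosphonocrotonate, ethyl (E)-4-(diethoxyphosphoryl)-3-methylbut-2-enoate | CCOC(=O)/C=C(\C)CP(=O)(OCC)OCC | starting material
16 | left C15 dienoate, ethyl (2E,4E)-3-methyl-5-[(3R,5R,6S)-3,6-epoxy-5-(TMS-oxy) ring]penta-2,4-dienoate | CCOC(=O)/C=C(C)/C=C/[C@]12O[C@H](CC1(C)C)C[C@@]2(C)O[Si](C)(C)C | intermediate
17 | left C15 allylic alcohol (2E,4E) | OC/C=C(C)/C=C/[C@]12O[C@H](CC1(C)C)C[C@@]2(C)O[Si](C)(C)C | intermediate
18 | left C15 allylic bromide (2E,4E) | BrC/C=C(C)/C=C/[C@]12O[C@H](CC1(C)C)C[C@@]2(C)O[Si](C)(C)C | intermediate (not isolated)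
19 | left C15 triphenylphosphonium bromide (5-O-TMS) | [Br-].c1ccccc1[P+](c1ccccc1)(c1ccccc1)C/C=C(C)/C=C/[C@]12O[C@H](CC1(C)C)C[C@@]2(C)O[Si](C)(C)C | intermediate
20 | (2E,4E,6E)-2,7-dimethylocta-2,4,6-trienedial | O=C/C(C)=C/C=C/C=C(C)/C=O | starting material
21 | 11Z isomer of the C25 apo-aldehyde | CC(/C=C\C=C(C)\C=C\[C@]12O[C@H](CC1(C)C)C[C@@]2(C)O[Si](C)(C)C)=C\C=C\C=C(C)\C=O | intermediate (not isolated)
22 | all-E C25 apo-aldehyde, (3R,5R,6S)-3,6-epoxy-5-(TMS-oxy)-5,6-dihydro-12'-apo-β-caroten-12'-al | CC(/C=C/C=C(C)/C=C/[C@]12O[C@H](CC1(C)C)C[C@@]2(C)O[Si](C)(C)C)=C\C=C\C=C(C)\C=O | intermediate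
23 | (3R,6S)-3-O-TBDPS-7-O-TBS enediol | CC(C)(C)[Si](C)(C)OC[C@]1(O)C(C)(C)C[C@@H](O[Si](c2ccccc2)(c2ccccc2)C(C)(C)C)C=C1C | intermediate
24 | (3R,6S)-3-O-TBDPS-4-ene-6,7-diol | OC[C@]1(O)C(C)(C)C[C@@H](O[Si](c2ccccc2)(c2ccccc2)C(C)(C)C)C=C1C | intermediate
25 | (3R,6S)-7-O-Boc carbonate of diol 24 | CC(C)(C)OC(=O)OC[C@]1(O)C(C)(C)C[C@@H](O[Si](c2ccccc2)(c2ccccc2)C(C)(C)C)C=C1C | intermediate
26 | (3R,4R,5R,6R)-4-iodo 5,7-cyclic carbonate (cis-fused, 6-OH free, 3-O-TBDPS) | O=C1OC[C@]2(O)C(C)(C)C[C@@H](O[Si](c3ccccc3)(c3ccccc3)C(C)(C)C)[C@@H](I)[C@]2(C)O1 | intermediate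
27 | (3R,5S,6R)-5,7-cyclic carbonate | O=C1OC[C@]2(O)C(C)(C)C[C@@H](O[Si](c3ccccc3)(c3ccccc3)C(C)(C)C)C[C@]2(C)O1 | intermediate
28 | (3R,5S,6R)-3-O-TBDPS ring 5,6,7-triol (5-OH trans to 6-OH) | OC[C@]1(O)C(C)(C)C[C@@H](O[Si](c2ccccc2)(c2ccccc2)C(C)(C)C)C[C@]1(C)O | intermediate
29 | (3R,5S,6S)-3-O-TBDPS-5,6-dihydroxy C10 aldehyde | O=C[C@]1(O)C(C)(C)C[C@@H](O[Si](c2ccccc2)(c2ccccc2)C(C)(C)C)C[C@]1(C)O | intermediate
30 | 5,6-bis-O-TMS ether of aldehyde 29 | O=C[C@]1(O[Si](C)(C)C)C(C)(C)C[C@@H](O[Si](c2ccccc2)(c2ccccc2)C(C)(C)C)C[C@]1(C)O[Si](C)(C)C | intermediate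
31 | right C15 dienoate (2E,4E; 3R,5S,6S) | CCOC(=O)/C=C(C)/C=C/[C@]1(O[Si](C)(C)C)C(C)(C)C[C@@H](O[Si](c2ccccc2)(c2ccccc2)C(C)(C)C)C[C@]1(C)O[Si](C)(C)C | intermediate
32 | right C15 allylic alcohol | OC/C=C(C)/C=C/[C@]1(O[Si](C)(C)C)C(C)(C)C[C@@H](O[Si](c2ccccc2)(c2ccccc2)C(C)(C)C)C[C@]1(C)O[Si](C)(C)C | intermediate
33 | right C15 allylic bromide | BrC/C=C(C)/C=C/[C@]1(O[Si](C)(C)C)C(C)(C)C[C@@H](O[Si](c2ccccc2)(c2ccccc2)C(C)(C)C)C[C@]1(C)O[Si](C)(C)C | intermediate (not isolated)
34 | right C15 triphenylphosphonium bromide | [Br-].c1ccccc1[P+](c1ccccc1)(c1ccccc1)C/C=C(C)/C=C/[C@]1(O[Si](C)(C)C)C(C)(C)C[C@@H](O[Si](c2ccccc2)(c2ccccc2)C(C)(C)C)C[C@]1(C)O[Si](C)(C)C | intermediate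
35 | 11'Z isomer of the silylated C40 carotenoid | CC(/C=C/C=C(C)/C=C/[C@]12O[C@H](CC1(C)C)C[C@@]2(C)O[Si](C)(C)C)=C\C=C\C=C(C)\C=C/C=C(C)/C=C/[C@]1(O[Si](C)(C)C)C(C)(C)C[C@@H](O[Si](c2ccccc2)(c2ccccc2)C(C)(C)C)C[C@]1(C)O[Si](C)(C)C | intermediate (not isolated)
36 | all-E 5-O-TMS, 5',6'-bis-O-TMS, 3'-O-TBDPS ether of the target | CC(/C=C/C=C(C)/C=C/[C@]12O[C@H](CC1(C)C)C[C@@]2(C)O[Si](C)(C)C)=C\C=C\C=C(C)\C=C\C=C(C)\C=C\[C@]1(O[Si](C)(C)C)C(C)(C)C[C@@H](O[Si](c2ccccc2)(c2ccccc2)C(C)(C)C)C[C@]1(C)O[Si](C)(C)C | intermediate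
37 | CNP0261804.1, (3R,5R,6S,3'R,5'S,6'S)-3,6-epoxy-5,6,5',6'-tetrahydro-β,β-carotene-5,3',5',6'-tetrol | CC(/C=C/C=C(C)/C=C/[C@]12O[C@H](CC1(C)C)C[C@@]2(C)O)=C\C=C\C=C(C)\C=C\C=C(C)\C=C\[C@]1(O)C(C)(C)C[C@@H](O)C[C@]1(C)O | target

**Step count and risks**

Total: 29 steps. Longest linear sequence: 18 steps (steps 1–16, 28, 29; the triol branch through steps 17–27 is equally long).

Steps most likely to fail:

1. Step 9. The secondary triflate may be lost by elimination, or by fragmentation or oxetane closure through the neighbouring 5-hydroxyl, before the boat-shaped transannular displacement by O6 takes place. Fallback, from 8 back to 11: close the bridge before a free 5-hydroxyl exists. Benzoate 8 is methanolysed (K2CO3, MeOH) with the epoxide kept, giving the (3S,4R,5R,6R)-4,5-epoxy-3,6-diol F1. Its secondary hydroxyl is mesylated (MsCl, Et3N, CH2Cl2) to the 3-O-mesylate F2. NaH in THF then lets the 6-alkoxide displace C3 with inversion to the 3,6:4,5-diepoxide F3, where the C5 oxygen is still tied up in the epoxide and cannot fragment. Li[BHEt3] opens the exo epoxide at the less substituted C4 and gives 11.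

2. Step 20. Iodonium formation on the face flanked by the silyloxy group may be slow, which would leave room for attack by the free 6-hydroxyl or for carbonate migration instead of the tethered delivery to C5. Fallback, from 24 back to 28: replace tethered delivery by substrate-controlled epoxidation. Diol 24 is converted (2,2-dimethoxypropane, pyridinium p-toluenesulfonate) into the 6,7-O-isopropylidene acetal F4, which removes the hydroxyl that would direct a peracid. mCPBA (NaHCO3, CH2Cl2) should then epoxidise C4=C5 anti to the two allylic oxygens, giving the 4,5-epoxide F5. LiAlH4 opens it at C4 to the 5-hydroxy acetonide F6, and aqueous acetic acid releases triol 28.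

3. Step 5. Enantiomer discrimination or the rate of acylation may be poor for this congested, fully substituted cyclohexenol. Fallback, from 5 back to 6: classical resolution through diastereomers. Racemic 5 is acylated at O3 with (1S)-camphanic chloride (Et3N, DMAP, CH2Cl2), and the diastereomeric esters are separated by chromatography or crystallisation. The (3R,6S)-diol 3-O-(1S)-camphanate F7 is then methanolysed (K2CO3, MeOH) to 6.

Further compounds
F1 | step 9 | (3S,4R,5R,6R)-4,5-epoxy-7-(TBS-oxy) ring 3,6-diol (3-epimer of 7) | CC(C)(C)[Si](C)(C)OC[C@]1(O)C(C)(C)C[C@H](O)[C@H]2O[C@@]12C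
F2 | step 9 | 3-O-mesylate of F1 | CC(C)(C)[Si](C)(C)OC[C@]1(O)C(C)(C)C[C@H](OS(C)(=O)=O)[C@H]2O[C@@]12C
F3 | step 9 | (3R,4R,5R,6R)-3,6:4,5-diepoxide 7-O-TBS ether (exo epoxide on the 7-oxabicyclo[2.2.1]heptane) | CC(C)(C)[Si](C)(C)OC[C@]12O[C@H](CC1(C)C)[C@H]3O[C@@]23C
F4 | step 20 | 6,7-O-isopropylidene acetal of diol 24 | CC1(C)OC[C@]2(O1)C(C)(C)C[C@@H](O[Si](c3ccccc3)(c3ccccc3)C(C)(C)C)C=C2C
F5 | step 20 | 4,5-epoxide of F4, anti to O3 and O6 | CC1(C)OC[C@]2(O1)C(C)(C)C[C@@H](O[Si](c3ccccc3)(c3ccccc3)C(C)(C)C)[C@@H]4O[C@]24C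
F6 | step 20 | 5-hydroxy 6,7-acetonide (5-OH trans to O6) | CC1(C)OC[C@]2(O1)C(C)(C)C[C@@H](O[Si](c3ccccc3)(c3ccccc3)C(C)(C)C)C[C@]2(C)O
F7 | step 5 | (3R,6S)-diol 3-O-(1S)-camphanate | CC(C)(C)[Si](C)(C)OC[C@]1(O)C(C)(C)C[C@@H](OC(=O)[C@@]23CC[C@@](C)(C(=O)O2)C3(C)C)C=C1C
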